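Ring B is not brought in as an arene but grown on the finished chromone. Its guaiacol pattern (free 3'-OH on the carbon next to C4'-OMe, with C1' para to C4') maps onto 3-methoxyfuran, whose ring oxygen becomes the 3'-hydroxyl, plus the two alkyne carbons (C1', C2') of a 2-ethynylchromone. One operation, a regioselective furan–alkyne [4+2] cycloaddition followed by acid opening of the oxygen bridge, forms C2'–C3' and C1'–C6', closes ring B and delivers the unprotected phenol, which is the target itself. The precursor is 2-ethynyl-5,6,7,8-tetramethoxychromen-4-one, made from a fully oxygenated o-hydroxyacetophenone by Claisen condensation with a silyl-capped propiolate, cyclodehydration and desilylation.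

Key step: step 7

Remark: the target has no stereocentre; the only stereocentres in the route are the two bridgehead carbons of the transient cycloadduct 12, which forms as a racemate and loses them on aromatisation. Acetophenone locants (C1 = acyl-bearing carbon) are used for 3, 4, 5 and 7, and primed ring B locants for 12.

Step 1
Reactants: 1 3,4,5-trimethoxyphenol
Product: 3 1-(6-hydroxy-2,3,4-trimethoxyphenyl)ethan-1-one (2-hydroxy-4,5,6-trimethoxyacetophenone), via difluoroboron chelate 2 (not isolated)
Conditions: AcOH, BF3·OEt2 (3 equiv), 85 °C; then H2O, 60 °C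
Reagents that add atoms: acetic acid, CC(=O)O
Why: BF3-mediated Friedel–Crafts C-acylation (Fries-type ortho-acylation) of an electron-rich phenol, in which the two open ring positions of 1 are equivalent and both ortho to OH, and the ortho-hydroxy ketone is held as its O,O-difluoroboron chelate 2, which stops a second acylation and is hydrolysed on aqueous warming.

Step 2
Reactants: 3 1-(6-hydroxy-2,3,4-trimethoxyphenyl)ethan-1-one
Product: 4 1-(3-bromo-2-hydroxy-4,5,6-trimethoxyphenyl)ethan-1-one
Conditions: NBS (1.05 equiv), MeCN, 0 °C to rt
Reagents that add atoms: N-bromosuccinimide, O=C1CCC(=O)N1Br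
Why: Electrophilic aromatic bromination at C3, the only unsubstituted ring carbon, which is activated by the ortho hydroxyl and by ortho and para methoxy groups, while acid-free NBS should leave the hydrogen-bonded methyl ketone unbrominated.

Step 3
Reactants: 4 1-(3-bromo-2-hydroxy-4,5,6-trimethoxyphenyl)ethan-1-one
Product: 5 1-(2-hydroxy-3,4,5,6-tetramethoxyphenyl)ethan-1-one
Conditions: NaOMe (5 equiv), CuBr (0.2 equiv), DMF/MeOH, 110 °C; aq. HCl work-up
Reagents that add atoms: sodium methoxide, C[O-].[Na+]
Why: Ullmann-type copper-catalysed methoxylation of an aryl bromide, the reaction type that converts ortho-bromophenols such as 5-bromovanillin into their methyl ethers; under NaOMe the substrate is a phenoxide, which assists copper at the neighbouring C–Br bond and shields the ketone from aldol chemistry.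

Step 4
Reactants: 5 1-(2-hydroxy-3,4,5,6-tetramethoxyphenyl)ethan-1-one; 6 ethyl 3-(trimethylsilyl)prop-2-ynoate
Product: 8 5,6,7,8-tetramethoxy-2-[(trimethylsilyl)ethynyl]-4H-chromen-4-one, via silylalkynyl 1,3-diketone 7 (not isolated)
Conditions: LiN(SiMe3)2 (3.3 equiv), THF, −78 °C; 6, −78 to −30 °C; AcOH quench; crude 7, p-TsOH·H2O (0.2 equiv), toluene, 70 °C
Reagents that add atoms: none
Why: Crossed Claisen condensation of the dilithiated o-hydroxyacetophenone (phenoxide plus methyl-ketone enolate) with the activated ynoate 6, followed by the classical acid cyclodehydration of a 1-(2-hydroxyaryl)-1,3-diketone (6-exo-trig hemiketal formation at the alkynyl ketone, then loss of water) to the chromone; the trimethylsilyl cap hinders attack at the alkyne terminus in both stages.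

Step 5
Reactants: 8 5,6,7,8-tetramethoxy-2-[(trimethylsilyl)ethynyl]-4H-chromen-4-one
Product: 9 2-ethynyl-5,6,7,8-tetramethoxy-4H-chromen-4-one
Conditions: n-Bu4NF (1.1 equiv), AcOH (1.5 equiv), THF, −20 to 0 °C
Reagents that add atoms: none
Why: Fluoride-induced protodesilylation of an alkynylsilane; acetic acid protonates the acetylide as it forms and keeps the medium non-basic, so the electrophilic terminal alkyne of 9 is not exposed to alkoxide or unbuffered fluoride.

Step 6
Reactants: 10 3-bromofuran
Product: 11 3-methoxyfuran
Conditions: NaOMe (3 equiv), CuBr (0.1 equiv), MeOH/NMP, 100 °C, sealed vessel; pentane extraction, distillation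
Reagents that add atoms: sodium methoxide, C[O-].[Na+]
Why: Ullmann-type copper-catalysed C–O coupling of a heteroaryl bromide with methoxide, as applied to 3-bromothiophene; the furan carries no other reactive group and the volatile ether is taken off by distillation.

Step 7
Reactants: 9 2-ethynyl-5,6,7,8-tetramethoxy-4H-chromen-4-one; 11 3-methoxyfuran
Product: 13 3'-demethylnobiletin [2-(3-hydroxy-4-methoxyphenyl)-5,6,7,8-tetramethoxy-4H-chromen-4-one], via oxanorbornadiene cycloadduct 12 (not isolated)
Conditions: 11 (4 equiv), ZnI2 (0.3 equiv), CH2Cl2, 0 °C to rt; evaporate; TFA (0.2 equiv), CH2Cl2, rt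
Reagents that add atoms: none
Why: Zinc coordination at the C4 carbonyl (chelated by the 5-methoxy oxygen) lowers the LUMO of the vinylogous ynone, so the electron-rich diene 11 should add across the alkyne, not the less accessible chromone C2=C3 bond, in a normal-demand Diels–Alder reaction that is concerted but strongly asynchronous, furan C2 bonding first to the terminal alkyne carbon. The closest known reaction type is the cycloaddition of 3-alkoxyfurans with acetylenic esters and ketones followed by acid isomerisation of the 7-oxanorbornadiene to a phenol; here that reaction is applied to an alkyne activated through the chromone C2=C3 bond, a dienophile that has not been tested. Ring B closes as the six-membered carbocycle of the [4+2] addition (C2'–C3' and C1'–C6' formed on one face of the furan); acid then releases the bridging oxygen from C6', and proton loss from C3' gives the arene. The two bridgehead stereocentres of racemic 12 are erased on aromatisation, so no stereocontrol is needed. Two regiochemical choices matter and the methoxy group sets both: it makes furan C2 the most nucleophilic terminus, matching the δ-electrophilic terminal alkyne carbon, and it stabilises through the C4'=C5' enol ether the cation formed by breaking C6'–O, so the oxygen stays on C3' next to C4'-OMe.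

Compound list
1 | 3,4,5-trimethoxyphenol | COc1cc(O)cc(OC)c1OC | starting material
2 | O,O-difluoroboron chelate of 3 (BF2 bridging the phenol oxygen and the ketone oxygen; formed in the flask, not isolated) | CC1=[O+][B-](F)(F)Oc2cc(OC)c(OC)c(OC)c21 | intermediate
3 | 1-(6-hydroxy-2,3,4-trimethoxyphenyl)ethan-1-one (2-hydroxy-4,5,6-trimethoxyacetophenone) | CC(=O)c1c(O)cc(OC)c(OC)c1OC | intermediate
4 | 1-(3-bromo-2-hydroxy-4,5,6-trimethoxyphenyl)ethan-1-one | CC(=O)c1c(O)c(Br)c(OC)c(OC)c1OC | intermediate
5 | 1-(2-hydroxy-3,4,5,6-tetramethoxyphenyl)ethan-1-one | CC(=O)c1c(O)c(OC)c(OC)c(OC)c1OC | intermediate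
6 | ethyl 3-(trimethylsilyl)prop-2-ynoate | CCOC(=O)C#C[Si](C)(C)C | starting material
7 | 1-(2-hydroxy-3,4,5,6-tetramethoxyphenyl)-5-(trimethylsilyl)pent-4-yne-1,3-dione (formed in the flask, not isolated) | COc1c(OC)c(OC)c(O)c(C(=O)CC(=O)C#C[Si](C)(C)C)c1OC | intermediate
8 | 5,6,7,8-tetramethoxy-2-[(trimethylsilyl)ethynyl]-4H-chromen-4-one | C[Si](C)(C)C#Cc1cc(=O)c2c(OC)c(OC)c(OC)c(OC)c2o1 | intermediate
9 | 2-ethynyl-5,6,7,8-tetramethoxy-4H-chromen-4-one | C#Cc1cc(=O)c2c(OC)c(OC)c(OC)c(OC)c2o1 | intermediate
10 | 3-bromofuran | Brc1ccoc1 | starting material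
11 | 3-methoxyfuran | COc1ccoc1 | intermediate
12 | 2-(5-methoxy-7-oxabicyclo[2.2.1]hepta-2,5-dien-2-yl)-5,6,7,8-tetramethoxy-4H-chromen-4-one, racemic, one enantiomer drawn (formed in the flask, not isolated) | COC1=C[C@@H]2O[C@H]1C=C2c3cc(=O)c4c(OC)c(OC)c(OC)c(OC)c4o3 | intermediate
13 | 3'-demethylnobiletin, 2-(3-hydroxy-4-methoxyphenyl)-5,6,7,8-tetramethoxy-4H-chromen-4-one | COc1ccc(-c2cc(=O)c3c(OC)c(OC)c(OC)c(OC)c3o2)cc1O | target

Total step count: 7
Longest linear sequence: 6 steps (steps 1 to 5, then step 7); step 6 is a one-step side branch.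

Steps most likely to fail

1. Step 7. The alkyne is activated only through the C2=C3 bond and may be too weak an acceptor, so that no cycloaddition takes place. Under the Lewis acid the furan may instead add as a carbon nucleophile and re-aromatise by proton loss (conjugate alkenylation). The diene may also be consumed by acid-induced oligomerisation, or the bridge may open at the other C–O bond. The fallback sets out from 5 and comes back at 13 by established flavone chemistry. Claisen–Schmidt condensation of 5 with commercial 3-(benzyloxy)-4-methoxybenzaldehyde (KOH, EtOH, rt) should give (E)-3-[3-(benzyloxy)-4-methoxyphenyl]-1-(2-hydroxy-3,4,5,6-tetramethoxyphenyl)prop-2-en-1-one F1. Iodine-catalysed oxidative cyclisation in DMSO at 120 °C should then give 2-[3-(benzyloxy)-4-methoxyphenyl]-5,6,7,8-tetramethoxy-4H-chromen-4-one F2. Hydrogenolysis (H2, Pd/C, EtOAc/MeOH, rt) frees the 3'-hydroxyl to give 13.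

2. Step 4. Conjugate addition of the enolate or the amide base to the ynoate may compete with acyl substitution, and the base may strip the silyl group. In the acid stage the enol oxygen may close 6-endo onto the alkyne in place of phenol closure onto the carbonyl. The fallback sets out from 5 and comes back at 9, bypassing step 5 as well. Claisen condensation of 5 with diethyl oxalate (NaOEt, EtOH, reflux) should give ethyl 4-(2-hydroxy-3,4,5,6-tetramethoxyphenyl)-2,4-dioxobutanoate F3, which is not isolated. HCl in EtOH closes it to ethyl 5,6,7,8-tetramethoxy-4-oxo-4H-chromene-2-carboxylate F4. NaBH4 in MeOH/THF at 0 °C reduces the activated ester to 2-(hydroxymethyl)-5,6,7,8-tetramethoxy-4H-chromen-4-one F5, and MnO2 in CH2Cl2 oxidises this to 5,6,7,8-tetramethoxy-4-oxo-4H-chromene-2-carbaldehyde F6. Seyferth–Gilbert homologation with dimethyl (1-diazo-2-oxopropyl)phosphonate (K2CO3, MeOH, 0 °C, short contact) then gives 9.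

3. Step 6. Substitution at the unactivated furan 3-position may be slow, with decomposition at the temperature needed, and the volatile, acid-labile ether may be lost on isolation from the solvent mixture. The fallback sets out from 10 and comes back at 11 through non-volatile, carboxylate-anchored intermediates. Deprotonation of 10 at C2 (LiN(i-Pr)2, THF, −78 °C) and carboxylation with CO2 should give 3-bromofuran-2-carboxylic acid F7. Its bromide, now activated by the ortho carboxylate, should undergo copper-catalysed methoxylation (NaOMe, CuBr, MeOH, reflux) to 3-methoxyfuran-2-carboxylic acid F8. Protodecarboxylation with copper powder in quinoline at about 200 °C then lets 11 distil from the flask.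

Further compounds
F1 | step 7 | (E)-3-[3-(benzyloxy)-4-methoxyphenyl]-1-(2-hydroxy-3,4,5,6-tetramethoxyphenyl)prop-2-en-1-one | COc1ccc(/C=C/C(=O)c2c(O)c(OC)c(OC)c(OC)c2OC)cc1OCc1ccccc1
F2 | step 7 | 2-[3-(benzyloxy)-4-methoxyphenyl]-5,6,7,8-tetramethoxy-4H-chromen-4-one | COc1ccc(-c2cc(=O)c3c(OC)c(OC)c(OC)c(OC)c3o2)cc1OCc1ccccc1
F3 | step 4 | ethyl 4-(2-hydroxy-3,4,5,6-tetramethoxyphenyl)-2,4-dioxobutanoate | CCOC(=O)C(=O)CC(=O)c1c(O)c(OC)c(OC)c(OC)c1OC
F4 | step 4 | ethyl 5,6,7,8-tetramethoxy-4-oxo-4H-chromene-2-carboxylate | CCOC(=O)c1cc(=O)c2c(OC)c(OC)c(OC)c(OC)c2o1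
F5 | step 4 | 2-(hydroxymethyl)-5,6,7,8-tetramethoxy-4H-chromen-4-one | OCc1cc(=O)c2c(OC)c(OC)c(OC)c(OC)c2o1
F6 | step 4 | 5,6,7,8-tetramethoxy-4-oxo-4H-chromene-2-carbaldehyde | O=Cc1cc(=O)c2c(OC)c(OC)c(OC)c(OC)c2o1
F7 | step 6 | 3-bromofuran-2-carboxylic acid | OC(=O)c1occc1Br
F8 | step 6 | 3-methoxyfuran-2-carboxylic acid | COc1ccoc1C(=O)O
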